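A direct plan would acylate tryptamine A1 with 2-(2,4-dibromophenyl)acetic acid A2 to amide A3 and close the N-tryptophyl oxindole A4 by an intramolecular amide N-arylation catalysed by CuI.
It would then turn A4 in one pot (lactam activation, C-glyoxylation, Bischler–Napieralski-type closure, methanolysis) into the 6,7-dihydro ketoester A5 and dehydrogenate A5 to the target.
Its weakest steps would be:
- the one-pot conversion of A4, which would ask a single acylating reagent for three different events next to a second free indole and an acidic lactam CH2;
- the N-arylation, which would have to choose the ortho over the para C–Br bond and the amide over the indole N–H;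
- the closing dehydrogenation, which would add a step without adding complexity and expose an N–H indole to a strong oxidant.

Numbering follows 12H-pyrido[1,2-a:3,4-b']diindole: indole A (brominated) contains N5, C12b and C13, ring C is N5–C6–C7–C7a–C12a–C12b, indole B contains N12–H. The route disconnects N5–C12b and C7–C7a at the bridgehead nitrogen. The nitrogen of 5-bromo-2-iodoaniline receives a C6–C7 acetal arm and an alkyne that brings C12b, C13 and indole B. In one flask, Ph3PAuNTf2 closes the pyrrole ring of indole A by hydroamination and acid closes ring C at the nucleophilic C7a with loss of two methanol molecules, so ring C arises aromatic. Bromide-selective amination, multi-event acylation and dehydrogenation all disappear; C13 is acylated last.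

Key step: step 4

Remark: the target is achiral, so no stereocentre has to be set; compound 2 is used as its commercial aqueous solution.

Step 1
Reactants: 1 5-bromo-2-iodoaniline; 2 dimethoxyacetaldehyde (60 wt% in water)
Product: 4 5-bromo-N-(2,2-dimethoxyethyl)-2-iodoaniline, via N-aryl imine 3 (not isolated)
Conditions: 2 (1.5 equiv), NaBH(OAc)3 (3 equiv), AcOH (2 equiv), ClCH2CH2Cl, rt
Reagents that add atoms: none
Why: Direct reductive amination with an acetoxyborohydride: the aldehyde condenses with the weakly basic aniline to imine 3, whose protonated form is reduced faster than the aldehyde, while the ortho iodine and the low nucleophilicity of product 4 stop a second alkylation and the C–I, C–Br and acetal groups are inert; no stereocentre is formed.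

Step 2
Reactants: 5 1H-indole-2-carbaldehyde
Product: 6 2-ethynyl-1H-indole
Conditions: dimethyl (1-diazo-2-oxopropyl)phosphonate (1.3 equiv), K2CO3 (2.5 equiv), MeOH, 0 °C → rt; kept cold in solution and used at once
Reagents that add atoms: dimethyl (1-diazo-2-oxopropyl)phosphonate COP(=O)(OC)C(=[N+]=[N-])C(C)=O
Why: Seyferth–Gilbert homologation in its Ohira–Bestmann form: methoxide cleaves the acetyl group of the reagent, the resulting diazomethylphosphonate anion olefinates the aldehyde (Horner–Wadsworth–Emmons type), and the diazoalkene loses N2 to an alkylidene carbene that gives the terminal alkyne by 1,2-hydrogen shift; no stereocentre is formed.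

Step 3
Reactants: 4 5-bromo-N-(2,2-dimethoxyethyl)-2-iodoaniline; 6 2-ethynyl-1H-indole
Product: 7 5-bromo-N-(2,2-dimethoxyethyl)-2-[(1H-indol-2-yl)ethynyl]aniline
Conditions: Pd(PPh3)2Cl2 (3 mol%), CuI (5 mol%), Et3N/THF, rt, Ar, slow addition of 6
Reagents that add atoms: none
Why: Sonogashira coupling: zerovalent palladium inserts into the C–I bond of 4 much faster than into its C–Br bond at room temperature and the alkynylcopper species formed from 6, CuI and Et3N transfers the alkyne, so the bromide, the acetal and both N–H groups are kept; no stereocentre is formed.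

Step 4
Reactants: 7 5-bromo-N-(2,2-dimethoxyethyl)-2-[(1H-indol-2-yl)ethynyl]aniline
Product: 10 3-bromo-12H-pyrido[1,2-a:3,4-b']diindole, via biindole acetal 8 (not isolated), via methoxy dihydro pentacycle 9 (not isolated)
Conditions: Ph3PAuNTf2 (3 mol%), ClCH2CH2Cl (0.02 M), 50 °C until 7 is consumed; then CH3SO3H (2 equiv), 60 °C, same flask; aq. NaHCO3
Reagents that add atoms: none
Why: The cationic monovalent gold complex activates the alkyne, N5 adds anti to C12b in a 5-endo-dig closure and protodeauration at C13 gives biindole 8, the closest known reaction type being the gold-catalysed hydroamination of 2-alkynylanilines to indoles. Acid added only after 7 is consumed ionises the acetal of 8 to an oxocarbenium ion at C7, which C7a (C3 of indole B) attacks in a 6-exo-trig Friedel–Crafts closure (exo with respect to the oxocarbenium C=O bond) to 9, the closest known type being the Pomeranz–Fritsch/Bradsher cyclodehydration of N-(2,2-dialkoxyethyl) azoles onto a neighbouring arene. The C7 methoxy group of 9 sits at an indol-3-ylmethyl position, ionises again and loss of the C6 proton makes ring C aromatic without any oxidant. The only stereocentre formed, C7 of 9, is racemic and transient and vanishes in this elimination. The step needs three selectivities: N5 is the only nucleophile that can reach the alkyne through a five-membered transition state (N12 or C7a would close three- or four-membered rings), gold does not insert into the C–Br bond, and the oxocarbenium ion ends at C7a and not at N12 because N-attack gives an N,O-aminal that reopens under acid whereas C-attack is made irreversible by aromatisation, while C13 cannot reach C7. Holding back the acid until hydroamination is complete prevents a Prins-type attack of the alkyne on the oxocarbenium ion, and high dilution suppresses capture between molecules.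

Step 5
Reactants: 10 3-bromo-12H-pyrido[1,2-a:3,4-b']diindole
Product: 12 methyl 2-(3-bromo-12H-pyrido[1,2-a:3,4-b']diindol-13-yl)-2-oxoacetate, via glyoxylyl chloride 11 (not isolated)
Conditions: (COCl)2 (1.3 equiv), THF/CH2Cl2, 0 °C; then MeOH (excess), 0 °C → rt; aq. NaHCO3
Reagents that add atoms: oxalyl chloride O=C(Cl)C(=O)Cl; methanol CO
Why: Friedel–Crafts-type C-glyoxylation of an indole 3-position with oxalyl chloride followed by methanolysis: C13 is both C3 of indole A and the enamine β-carbon of N5 and hence the most nucleophilic carbon of 10, it gives acyl chloride 11 without Lewis acid, and methanol turns 11 (or its reversible N12 lactam) into the methyl ester while the C–Br bond and N12–H are untouched; no stereocentre is formed.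

## Compound list

1 | 5-bromo-2-iodoaniline | Nc1cc(Br)ccc1I | starting material
2 | dimethoxyacetaldehyde (2,2-dimethoxyacetaldehyde, 60 wt% in water) | COC(OC)C=O | starting material
3 | (E)-N-(5-bromo-2-iodophenyl)-2,2-dimethoxyethan-1-imine (not isolated) | COC(OC)/C=N/c1cc(Br)ccc1I | intermediate
4 | 5-bromo-N-(2,2-dimethoxyethyl)-2-iodoaniline | COC(OC)CNc1cc(Br)ccc1I | intermediate
5 | 1H-indole-2-carbaldehyde | O=Cc1cc2ccccc2[nH]1 | starting material
6 | 2-ethynyl-1H-indole | C#Cc1cc2ccccc2[nH]1 | intermediate
7 | 5-bromo-N-(2,2-dimethoxyethyl)-2-[(1H-indol-2-yl)ethynyl]aniline | COC(OC)CNc1cc(Br)ccc1C#Cc1cc2ccccc2[nH]1 | intermediate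
8 | 6-bromo-1-(2,2-dimethoxyethyl)-1H,1'H-2,2'-biindole (not isolated) | COC(OC)Cn1c(-c2cc3ccccc3[nH]2)cc2ccc(Br)cc21 | intermediate
9 | 3-bromo-7-methoxy-6,7-dihydro-12H-pyrido[1,2-a:3,4-b']diindole (racemic, not isolated) | COC1Cn2c(cc3ccc(Br)cc32)-c2[nH]c3ccccc3c21 | intermediate
10 | 3-bromo-12H-pyrido[1,2-a:3,4-b']diindole | c1c2ccc(Br)cc2n2ccc3c4ccccc4[nH]c3c12 | intermediate
11 | 2-(3-bromo-12H-pyrido[1,2-a:3,4-b']diindol-13-yl)-2-oxoacetyl chloride (not isolated) | O=C(Cl)C(=O)c1c2ccc(Br)cc2n2ccc3c4ccccc4[nH]c3c12 | intermediate
12 | methyl 2-(3-bromo-12H-pyrido[1,2-a:3,4-b']diindol-13-yl)-2-oxoacetate (achiral) | COC(=O)C(=O)c1c2ccc(Br)cc2n2ccc3c4ccccc4[nH]c3c12 | target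

Total steps: 5. Longest linear sequence: 4 steps (steps 1, 3, 4 and 5 from compound 1; step 2 is a one-step side branch).

Steps most likely to fail:

Step 4. The oxocarbenium ion may be captured between molecules, so that the electron-rich biindole oligomerises, or the acetal may ionise before hydroamination is complete and be attacked by the alkyne. The fallback sets out from 7, separates the two closures and changes both in kind. An anionic 5-endo-dig cyclisation (KOtBu, 2.5 equiv, N-methylpyrrolidone, rt; the anilide adds to the alkyne) would give biindole 8 as an isolated compound. Purified 8 would be hydrolysed in wet acetone with pyridinium p-toluenesulfonate to 2-(6-bromo-1H,1'H-2,2'-biindol-1-yl)acetaldehyde F1. The aldehyde of F1 would be hydroxyalkylated at C7a under this buffered acid to 3-bromo-6,7-dihydro-12H-pyrido[1,2-a:3,4-b']diindol-7-ol F2, and warming would dehydrate F2 to rejoin the route at 10.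

Step 2. Carbonate may deprotonate the indole N–H and make the 2-formyl group a poor acceptor, so that the olefination stalls, and the terminal alkyne may polymerise or homocouple on handling. The fallback sets out from 4 and places the alkyne on the aniline instead. Sonogashira coupling of 4 with ethynyltrimethylsilane (Pd(PPh3)2Cl2, CuI, Et3N, rt) would give 5-bromo-N-(2,2-dimethoxyethyl)-2-[(trimethylsilyl)ethynyl]aniline F3. K2CO3 in methanol would then free 5-bromo-N-(2,2-dimethoxyethyl)-2-ethynylaniline F4. A second iodide-selective Sonogashira coupling with commercial 2-iodo-1-(phenylsulfonyl)-1H-indole (O=S(=O)(c1ccccc1)n1c(I)cc2ccccc21) would give 5-bromo-N-(2,2-dimethoxyethyl)-2-{[1-(phenylsulfonyl)-1H-indol-2-yl]ethynyl}aniline F5. KOH in aqueous methanol/THF would remove the sulfonyl group to rejoin the route at 7; compounds 5 and 6 would then not be needed.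

Step 5. The hydrogen chloride set free may protonate C13 of the enamine-like heteroarene and stall the acylation, or acyl chloride 11 may acylate a second molecule of 10 to a symmetrical 1,2-diketone. The fallback sets out from 10 and reverses the polarity at C13. Iodination with N-iodosuccinimide (THF, 0 °C) would give 3-bromo-13-iodo-12H-pyrido[1,2-a:3,4-b']diindole F6. Deprotonation of N12–H with MeMgCl, iodine–magnesium exchange with iPrMgCl·LiCl at −20 °C (the aryl bromide does not exchange under these conditions) and addition of the C13 magnesium species to excess dimethyl oxalate at −40 °C would lead directly to 12.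

Further compounds

F1 | step 4 | 2-(6-bromo-1H,1'H-2,2'-biindol-1-yl)acetaldehyde | O=CCn1c(-c2cc3ccccc3[nH]2)cc2ccc(Br)cc21
F2 | step 4 | 3-bromo-6,7-dihydro-12H-pyrido[1,2-a:3,4-b']diindol-7-ol (racemic) | OC1Cn2c(cc3ccc(Br)cc32)-c2[nH]c3ccccc3c21
F3 | step 2 | 5-bromo-N-(2,2-dimethoxyethyl)-2-[(trimethylsilyl)ethynyl]aniline | COC(OC)CNc1cc(Br)ccc1C#C[Si](C)(C)C
F4 | step 2 | 5-bromo-N-(2,2-dimethoxyethyl)-2-ethynylaniline | COC(OC)CNc1cc(Br)ccc1C#C
F5 | step 2 | 5-bromo-N-(2,2-dimethoxyethyl)-2-{[1-(phenylsulfonyl)-1H-indol-2-yl]ethynyl}aniline | COC(OC)CNc1cc(Br)ccc1C#Cc1cc2ccccc2n1S(=O)(=O)c1ccccc1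
F6 | step 5 | 3-bromo-13-iodo-12H-pyrido[1,2-a:3,4-b']diindole | Ic1c2ccc(Br)cc2n2ccc3c4ccccc4[nH]c3c12
A1 | direct plan | tryptamine [2-(1H-indol-3-yl)ethan-1-amine] | NCCc1c[nH]c2ccccc12
A2 | direct plan | 2-(2,4-dibromophenyl)acetic acid | OC(=O)Cc1ccc(Br)cc1Br
A3 | direct plan | N-[2-(1H-indol-3-yl)ethyl]-2-(2,4-dibromophenyl)acetamide | O=C(Cc1ccc(Br)cc1Br)NCCc1c[nH]c2ccccc12
A4 | direct plan | 6-bromo-1-[2-(1H-indol-3-yl)ethyl]-1,3-dihydro-2H-indol-2-one | O=C1Cc2ccc(Br)cc2N1CCc1c[nH]c2ccccc12
A5 | direct plan | methyl 2-(3-bromo-6,7-dihydro-12H-pyrido[1,2-a:3,4-b']diindol-13-yl)-2-oxoacetate | COC(=O)C(=O)c1c2ccc(Br)cc2n2CCc3c4ccccc4[nH]c3-c12
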